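Everything rests on breaking the alkyl C–O bond of the secondary ester, so that the acid serves as an oxygen nucleophile and never needs acyl activation. The feature exploited is C1 of the allyl unit, the lone sp3 stereocentre, bonded to the ester O, the vinyl group and the 3,4,5-trimethoxyphenyl ring (ring positions C2 and C6 unsubstituted); it maps onto the substituted end of a 1-arylallyl-iridium cation. One asymmetric allylic esterification couples the halves, gives the branched isomer and sets S. Its precursors are achiral: linear (E)-cinnamyl tert-butyl carbonate 4 and acid 11, which already holds the Z-enoate (from a Z-alkenyl iodide by carbonylation) and the bought E-tiglate.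

Key step: step 8

Assumption: with O-nucleophiles at 1-arylallyl termini the (Sa,S,S) ligand is taken to give the S product. Because 4 is achiral, the mirror-image ligand gives the mirror-image ester, so the ligand hand is confirmed on a first small run (K2CO3/MeOH cleavage to the carbinol, then chiral HPLC or MTPA ester analysis).

Step 1
Reactants: 1 (E)-3,4,5-trimethoxycinnamic acid
Product: 3 (E)-3-(3,4,5-trimethoxyphenyl)prop-2-en-1-ol, via ethyl carbonic mixed anhydride 2 (not isolated)
Conditions: ClCO2Et (1.1 equiv), Et3N (1.1 equiv), THF, −10 °C; then NaBH4 (3 equiv), H2O, 0 °C to rt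
Reagents that add atoms: ethyl chloroformate CCOC(=O)Cl (its atoms are kept only in 2)
Why: Mixed carbonic anhydride activation followed by borohydride reduction, a standard one-flask conversion of cinnamic acids into cinnamyl alcohols: hydride attacks the more electrophilic acyl carbonyl of 2 and then the aldehyde in 1,2 fashion, so the E-alkene and the three aryl ethers are left alone.

Step 2
Reactants: 3 (E)-3-(3,4,5-trimethoxyphenyl)prop-2-en-1-ol
Product: 4 (E)-3-(3,4,5-trimethoxyphenyl)prop-2-en-1-yl tert-butyl carbonate
Conditions: Boc2O (1.3 equiv), Bu4NHSO4 (5 mol%), 30% aq NaOH, CH2Cl2, 0 °C to rt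
Reagents that add atoms: di-tert-butyl dicarbonate CC(C)(C)OC(=O)OC(=O)OC(C)(C)C
Why: O-tert-butoxycarbonylation of a primary alcohol with Boc2O under phase-transfer catalysis, in which the interfacial alkoxide attacks the dicarbonate and the cold two-phase medium holds back the symmetrical dicinnamyl carbonate; the group installed serves only as leaving group and latent base.

Step 3
Reactants: 5 (E)-crotonaldehyde
Product: 6 (Z)-2-iodobut-2-enal
Conditions: I2 (1.5 equiv), K2CO3 (1.2 equiv), DMAP (20 mol%), THF/H2O 1:1, rt; Na2S2O3 wash, crude 6 used at once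
Reagents that add atoms: iodine II
Why: α-Iodination of an enal by a Baylis–Hillman-type sequence (conjugate addition of DMAP, iodination of the enolate, loss of DMAP), which should deliver the more stable alkene with CHO trans to CH3, that is the Z-iodide.

Step 4
Reactants: 6 (Z)-2-iodobut-2-enal
Product: 7 (Z)-2-iodobut-2-en-1-ol
Conditions: NaBH4, MeOH, 0 °C
Reagents that add atoms: none
Why: Borohydride 1,2-reduction of an aldehyde, routine for α-iodoenals, which leaves the C–I bond and the alkene geometry untouched.

Step 5
Reactants: 7 (Z)-2-iodobut-2-en-1-ol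
Product: 8 2-(trimethylsilyl)ethyl (Z)-2-(hydroxymethyl)but-2-enoate
Conditions: PdCl2(PPh3)2 (5 mol%), CO (1 atm), Et3N (2 equiv), Me3SiCH2CH2OH (10 equiv, excess recovered by distillation), DMF, 60 °C
Reagents that add atoms: carbon monoxide [C-]#[O+]; 2-(trimethylsilyl)ethanol C[Si](C)(C)CCO
Why: Heck-type alkoxycarbonylation of an alkenyl iodide, in which oxidative addition to zerovalent palladium, CO insertion and alcoholysis all occur with retention at the sp2 carbon, so CO2R takes the place of iodine cis to CH3, while the large excess of the added primary alcohol should outrun capture of the acyl-palladium by the hydroxyl groups of 7 and 8.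

Step 6
Reactants: 8 2-(trimethylsilyl)ethyl (Z)-2-(hydroxymethyl)but-2-enoate; 9 tigloyl chloride, (E)-2-methylbut-2-enoyl chloride
Product: 10 2-(trimethylsilyl)ethyl (Z)-2-{[(E)-2-methylbut-2-enoyl]oxymethyl}but-2-enoate
Conditions: 9 (1.3 equiv), pyridine (2 equiv), CH2Cl2, 0 °C
Reagents that add atoms: none
Why: O-acylation of a primary allylic alcohol with an acid chloride (Einhorn variant of the Schotten–Baumann reaction), run cold and without DMAP or DABCO because such strongly nucleophilic amines add in SN2' fashion to acyloxymethyl enoates and would scramble the Z-alkene.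

Step 7
Reactants: 10 2-(trimethylsilyl)ethyl (Z)-2-{[(E)-2-methylbut-2-enoyl]oxymethyl}but-2-enoate
Product: 11 (Z)-2-{[(E)-2-methylbut-2-enoyl]oxymethyl}but-2-enoic acid
Conditions: Bu4NF/AcOH (1:1, 2.5 equiv), THF, 0 °C to rt; work-up with cold 0.5 M HCl
Reagents that add atoms: none
Why: Fluoride-induced 1,2-elimination (fragmentation) of a β-silylethyl ester, in which attack at silicon expels ethylene and the carboxylate, the acetic acid buffer keeps γ-deprotonation and loss of tiglate at bay, and neither the tiglate nor the Z-enoate offers fluoride a silicon handle.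

Step 8
Reactants: 4 (E)-3-(3,4,5-trimethoxyphenyl)prop-2-en-1-yl tert-butyl carbonate; 11 (Z)-2-{[(E)-2-methylbut-2-enoyl]oxymethyl}but-2-enoic acid
Product: 12 (S)-1-(3,4,5-trimethoxyphenyl)prop-2-en-1-yl (Z)-2-{[(E)-2-methylbut-2-enoyl]oxymethyl}but-2-enoate (CNP0203602.1)
Conditions: [Ir(cod)Cl]2 (2 mol%), L (4 mol%; L = (Sa,S,S)-O,O'-(1,1'-binaphthalene-2,2'-diyl) N,N-bis(1-phenylethyl)phosphoramidite), n-PrNH2, THF, 50 °C, then all volatiles removed in vacuo to leave [Ir(cod)(κ2-L)(L)]; then 4 (1.0 equiv), 11 (1.2 equiv), Cs2CO3 (10 mol%), THF, rt; filtration through silica at full conversion of 4, chromatography on neutral silica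
Reagents that add atoms: none
Why: Iridium-catalysed asymmetric allylic substitution with a carboxylate nucleophile (allylic esterification), a known reaction of linear 3-arylallyl electrophiles: the cyclometalated complex of monovalent iridium ionises 4 to a cationic η3-(1-arylallyl) complex of trivalent iridium, CO2 and tert-butoxide, and the alkoxide is protonated at once by 11, so the medium never turns basic. The carboxylate oxygen then attacks from outside the coordination sphere, anti to the metal, at the aryl-bearing allyl carbon, where the Ir–C bond is longest and positive charge is best carried; this makes the O–C(sp3) bond, leaves the terminal vinyl group and closes no ring. The S centre is under pure catalyst control, because 4 is achiral: the binaphthyl phosphoramidite metallacycle holds the allyl ligand by one face and anti attack translates that face into the configuration at C1. Branched over linear selectivity is needed and is secured by the aryl substituent itself, whose C2 and C6 are free of ortho groups and whose two meta-methoxy groups offset the twisted para-methoxy group. Chemoselectivity is needed as well: the allylic tiglate inside 11 is a primary carboxylate on a trisubstituted alkene that carries a substituent at the central allyl carbon, a pattern this catalyst does not ionise, and the absence of acyl activation and of nucleophilic amines spares the Z-enoate. Since 1-arylallyl carboxylates are themselves slowly ionised by the catalyst, 11 is used in slight excess, conversion is followed closely and the iridium is filtered off through silica as soon as 4 is consumed, which limits drift to the linear cinnamyl ester and loss of ee.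

Compound list
1 | (E)-3,4,5-trimethoxycinnamic acid | COc1cc(/C=C/C(=O)O)cc(OC)c1OC | starting material
2 | (E)-3,4,5-trimethoxycinnamic ethyl carbonic anhydride | COc1cc(/C=C/C(=O)OC(=O)OCC)cc(OC)c1OC | intermediate
3 | (E)-3-(3,4,5-trimethoxyphenyl)prop-2-en-1-ol | COc1cc(/C=C/CO)cc(OC)c1OC | intermediate
4 | (E)-3-(3,4,5-trimethoxyphenyl)prop-2-en-1-yl tert-butyl carbonate | COc1cc(/C=C/COC(=O)OC(C)(C)C)cc(OC)c1OC | intermediate
5 | (E)-crotonaldehyde | C/C=C/C=O | starting material
6 | (Z)-2-iodobut-2-enal | C/C=C(\I)C=O | intermediate
7 | (Z)-2-iodobut-2-en-1-ol | C/C=C(\I)CO | intermediate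
8 | 2-(trimethylsilyl)ethyl (Z)-2-(hydroxymethyl)but-2-enoate | C/C=C(\C(=O)OCC[Si](C)(C)C)CO | intermediate
9 | tigloyl chloride, (E)-2-methylbut-2-enoyl chloride | C/C=C(\C)C(=O)Cl | starting material
10 | 2-(trimethylsilyl)ethyl (Z)-2-{[(E)-2-methylbut-2-enoyl]oxymethyl}but-2-enoate | C/C=C(\C(=O)OCC[Si](C)(C)C)COC(=O)/C(C)=C/C | intermediate
11 | (Z)-2-{[(E)-2-methylbut-2-enoyl]oxymethyl}but-2-enoic acid | C/C=C(\C(=O)O)COC(=O)/C(C)=C/C | intermediate
12 | (S)-1-(3,4,5-trimethoxyphenyl)prop-2-en-1-yl (Z)-2-{[(E)-2-methylbut-2-enoyl]oxymethyl}but-2-enoate, CNP0203602.1 | C=C[C@H](OC(=O)/C(=C\C)COC(=O)/C(C)=C/C)c1cc(OC)c(OC)c(OC)c1 | target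

Total step count: 8. Longest linear sequence: 6 steps (5, 6, 7, 8, 10, 11, 12); the aryl branch (1 to 4) adds 2 steps and joins in step 8.

Steps most likely to fail

1. Step 8.
- **Risk:** The free acid may protonate the metallacycle so that turnover stalls. The branched ester may re-ionise, with drift to the linear isomer and erosion of ee. Facial control may be weak with this untested carboxylate.
- **Fallback, from 4 and 11 back to 12:** The stereocentre is set with an oxygen nucleophile whose product cannot re-ionise, and the union is moved to the acyl carbon.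
 - Carbonate 4 is treated with KOSiEt3 (2 equiv) and [Ir(cod)Cl]2 plus the same ligand L in CH2Cl2 at rt. This known silanolate variant of the allylic substitution should give (S)-triethyl{[1-(3,4,5-trimethoxyphenyl)prop-2-en-1-yl]oxy}silane F1.
 - Bu4NF in THF then releases (S)-1-(3,4,5-trimethoxyphenyl)prop-2-en-1-ol F2.
 - Separately, 11 is converted under neutral conditions with 1-chloro-N,N,2-trimethylprop-1-en-1-amine (CH2Cl2, 0 °C) into (Z)-2-{[(E)-2-methylbut-2-enoyl]oxymethyl}but-2-enoyl chloride F3.
 - F3 acylates F2 in the presence of 2,6-lutidine (CH2Cl2, 0 °C to rt) to give 12. The C–O bond at the stereocentre is not touched, and no nucleophilic amine is present.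

2. Step 5.
- **Risk:** The acyl-palladium may be captured by the hydroxyl group of the substrate or product (four-membered lactone closure or oligoester formation) instead of by the added alcohol. Geometry may also be lost by reversible hydropalladation.
- **Fallback, from 7 back to 8:** Polar carboxylation of a masked alcohol replaces the carbonylation.
 - TBSCl and imidazole in DMF give (Z)-tert-butyl[(2-iodobut-2-en-1-yl)oxy]dimethylsilane F4.
 - Iodine–magnesium exchange with iPrMgCl·LiCl (THF, −20 °C) proceeds with retention to give (Z)-[1-(tert-butyldimethylsilyloxy)but-2-en-2-yl]magnesium chloride F5.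
 - F5 is quenched at −40 °C with 2-(trimethylsilyl)ethyl chloroformate to give 2-(trimethylsilyl)ethyl (Z)-2-[(tert-butyldimethylsilyloxy)methyl]but-2-enoate F6.
 - AcOH/THF/H2O at rt removes the silyl ether without fluoride and returns 8.

3. Step 7.
- **Risk:** Base may induce vinylogous elimination or cleavage of the tiglate. Fluoride or carboxylate may undergo addition–elimination at the acyloxymethyl enoate, with Z/E scrambling.
- **Fallback, from 7 (with 9) back to 11:** The carboxyl group is carried as an acid-labile ester, so that neither fluoride nor base meets the sensitive diester.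
 - Carbonylation of 7 as in step 5, but with 4-methoxybenzyl alcohol as the added alcohol, gives 4-methoxybenzyl (Z)-2-(hydroxymethyl)but-2-enoate F7.
 - Acylation with 9 and pyridine as in step 6 gives 4-methoxybenzyl (Z)-2-{[(E)-2-methylbut-2-enoyl]oxymethyl}but-2-enoate F8.
 - Trifluoroacetic acid with anisole as cation trap (CH2Cl2, 0 °C) releases 11.

Further compounds
F1 | step 8 | (S)-triethyl{[1-(3,4,5-trimethoxyphenyl)prop-2-en-1-yl]oxy}silane | C=C[C@H](O[Si](CC)(CC)CC)c1cc(OC)c(OC)c(OC)c1
F2 | step 8 | (S)-1-(3,4,5-trimethoxyphenyl)prop-2-en-1-ol | C=C[C@H](O)c1cc(OC)c(OC)c(OC)c1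
F3 | step 8 | (Z)-2-{[(E)-2-methylbut-2-enoyl]oxymethyl}but-2-enoyl chloride | C/C=C(\C(=O)Cl)COC(=O)/C(C)=C/C
F4 | step 5 | (Z)-tert-butyl[(2-iodobut-2-en-1-yl)oxy]dimethylsilane | C/C=C(\I)CO[Si](C)(C)C(C)(C)C
F5 | step 5 | (Z)-[1-(tert-butyldimethylsilyloxy)but-2-en-2-yl]magnesium chloride | C/C=C(\[Mg]Cl)CO[Si](C)(C)C(C)(C)C
F6 | step 5 | 2-(trimethylsilyl)ethyl (Z)-2-[(tert-butyldimethylsilyloxy)methyl]but-2-enoate | C/C=C(\C(=O)OCC[Si](C)(C)C)CO[Si](C)(C)C(C)(C)C
F7 | step 7 | 4-methoxybenzyl (Z)-2-(hydroxymethyl)but-2-enoate | C/C=C(\C(=O)OCc1ccc(OC)cc1)CO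
F8 | step 7 | 4-methoxybenzyl (Z)-2-{[(E)-2-methylbut-2-enoyl]oxymethyl}but-2-enoate | C/C=C(\C(=O)OCc1ccc(OC)cc1)COC(=O)/C(C)=C/C
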